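The retrosynthesis cuts C7'–H first (carbinol back to aryl ketone). It then cuts C4–C7' and C3–O together, because the β-hydroxy ketone is an opened 2-isoxazoline (retro-(3+2)). Last it cuts C3–CH2Ar (cross-coupling), and C5 is raised to an acetal that carries the auxiliary.
Enabling feature: on the γ-butyrolactone ring (O1–C2–C3–C4–C5) the tertiary OH on C3 and the exocyclic carbon C7' on C4 are cis. Their oxygens are 1,3-related along O–C3–C4–C7'–O, which is the imprint of a 3-aryl-2-isoxazoline ring cis-fused on the C3–C4 bond. The plain OCH2 (C5) beside C4 can hold a temporary alkoxy stereocentre.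
Forward: the lactone ring is present from the first compound. C3 is brominated and benzylated, the isoxazoline ring is annulated onto C3=C4, and the acetal carbon is reduced to CH2 (the lactone opens and recloses). The N–O bond is then cleaved, the benzyl ethers are removed and the ketone is reduced last.
Stereochemistry: l-menthol fixes the (5R)-acetal, which sends the dipole to the opposite face, so C3 (S) and C4 arise together by suprafacial addition. C7' (R) comes from hydride delivered by boron bound to the C3 hydroxyl.
Both guaiacyl units come from O-benzylvanillin.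

Key step: step 8

Remark: butenolide 1 is taken as a catalogue compound; monocyclic lactones are numbered O1, C2 (C=O), C3, C4, C5 with C7' for the side-chain carbon, the bicycles as furo[3,4-d]isoxazoles (O1, N2, C3, C3a, C4, O5, C6, C6a), and the descriptor of the ring CH changes along the route only because its neighbours change CIP rank, never by inversion.

Step 1
Reactants: 1 (5R)-5-(l-menthyloxy)furan-2(5H)-one
Product: 3 (5R)-3-bromo-5-(l-menthyloxy)furan-2(5H)-one, via 3,4-dibromolactone 2 (not isolated)
Conditions: Br2, CH2Cl2, 0 °C to rt; then Et3N (1.1 equiv), 0 °C; recrystallisation from hexane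
Reagents that add atoms: bromine, BrBr
Why: Bromination–dehydrobromination of an enoate: anti addition of Br2 to C3=C4 gives 2, from which the amine removes the acidic C3–H with loss of the C4 bromide, and with barely more than one equivalent of Et3N at 0 °C the C5 acetal centre should stay (R), any epimer being removed on recrystallisation.

Step 2
Reactants: 4 4-benzyloxy-3-methoxybenzaldehyde
Product: 5 (4-benzyloxy-3-methoxyphenyl)methanol
Conditions: NaBH4, MeOH, 0 °C
Reagents that add atoms: none
Why: Borohydride reduction of an aromatic aldehyde, with no other reducible group in the molecule.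

Step 3
Reactants: 5 (4-benzyloxy-3-methoxyphenyl)methanol
Product: 6 4-benzyloxy-3-methoxybenzyl chloride
Conditions: SOCl2, CH2Cl2, 0 °C
Reagents that add atoms: thionyl chloride, O=S(Cl)Cl
Why: Deoxychlorination of an electron-rich benzylic alcohol with thionyl chloride is fast at 0 °C, leaves both ethers intact, and the sensitive chloride is carried on crude.

Step 4
Reactants: 6 4-benzyloxy-3-methoxybenzyl chloride
Product: 7 (4-benzyloxy-3-methoxybenzyl)zinc chloride (THF solution)
Conditions: Zn dust, LiCl, THF, 25 °C
Reagents that add atoms: zinc, [Zn]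
Why: LiCl-assisted direct insertion of zinc into a benzylic C–Cl bond proceeds at room temperature with little Wurtz-type homocoupling and tolerates the aryl ethers, the reagent being titrated and used as its THF solution.

Step 5
Reactants: 3 (5R)-3-bromo-5-(l-menthyloxy)furan-2(5H)-one; 7 (4-benzyloxy-3-methoxybenzyl)zinc chloride
Product: 8 (5R)-3-(4-benzyloxy-3-methoxybenzyl)-5-(l-menthyloxy)furan-2(5H)-one
Conditions: Pd(OAc)2 (2 mol %), SPhos (4 mol %), THF, 0 to 25 °C
Reagents that add atoms: none
Why: Negishi sp2–sp3 cross-coupling, in which zerovalent palladium inserts into the activated C3–Br bond of the α-bromo enoate, the benzylzinc reagent (no β-hydrogen) transmetalates and reductive elimination forms C3–CH2Ar under neutral conditions that leave the C5 acetal and the position of the ring double bond alone.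

Step 6
Reactants: 4 4-benzyloxy-3-methoxybenzaldehyde
Product: 9 (E)-4-benzyloxy-3-methoxybenzaldehyde oxime
Conditions: NH2OH·HCl, NaOAc, EtOH–H2O, rt
Reagents that add atoms: hydroxylamine hydrochloride, NO.Cl
Why: Acetate-buffered condensation of the aldehyde with hydroxylamine (oxime formation) should give the thermodynamically preferred (E)-aldoxime.

Step 7
Reactants: 9 (E)-4-benzyloxy-3-methoxybenzaldehyde oxime
Product: 10 (Z)-4-benzyloxy-N-hydroxy-3-methoxybenzimidoyl chloride
Conditions: NCS (1.0 equiv), DMF, 20–30 °C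
Reagents that add atoms: N-chlorosuccinimide, O=C1CCC(=O)N1Cl
Why: Chlorination of the aldoxime carbon with NCS in DMF is the standard route to hydroximoyl chlorides and, kept near room temperature with one equivalent of NCS, should outrun chlorination of the alkoxy-substituted ring.

Step 8
Reactants: 8 (5R)-3-(4-benzyloxy-3-methoxybenzyl)-5-(l-menthyloxy)furan-2(5H)-one; 10 (Z)-4-benzyloxy-N-hydroxy-3-methoxybenzimidoyl chloride
Product: 12 (3aR,4R,6aS)-3-(4-benzyloxy-3-methoxyphenyl)-6a-(4-benzyloxy-3-methoxybenzyl)-4-(l-menthyloxy)-3a,6a-dihydrofuro[3,4-d]isoxazol-6(4H)-one, via nitrile oxide 11 (not isolated)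
Conditions: 10 (3 equiv, in portions), solid NaHCO3, EtOAc, 25 to 45 °C
Reagents that add atoms: none
Why: Solid bicarbonate slowly strips HCl from 10, and the nitrile oxide 11 so released adds across C3=C4 of 8 in a concerted, suprafacial Huisgen 1,3-dipolar (3+2) cycloaddition, its carbon bonding to C4 and its oxygen to C3. The closest known reactions are nitrile oxide additions to 5-alkoxy-2(5H)-furanones, which occur anti to the alkoxy group, and to α-alkylated enoates and other trisubstituted alkenes, which put the oxygen on the fully substituted carbon. The single new ring, the five-membered 2-isoxazoline, closes by intermolecular annulation in which the C4–C and C3–O bonds form in the same step, and because the alkene is held cis inside the lactone the fusion can only be cis. Both new stereocentres are controlled by one element, the (R)-acetal carbon C5: its menthyloxy group blocks one face, the dipole comes in from the other, and suprafaciality then fixes the quaternary C–O centre (6aS) and the neighbouring CH (3aR) together. Regioselectivity is the second requirement and rests on the C3 benzyl group, which leaves room at C3 only for the slim oxygen terminus and sends the aryl-bearing carbon to the C4–H terminus. Slow release and an excess of 10 hold back dimerisation of the dipole while the sluggish alkene reacts, and the absence of a soluble amine spares the base-sensitive C5–H.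

Step 9
Reactants: 12 menthyloxy cycloadduct
Product: 13 (3aR,6aS)-3-(4-benzyloxy-3-methoxyphenyl)-6a-(4-benzyloxy-3-methoxybenzyl)-4-hydroxy-3a,6a-dihydrofuro[3,4-d]isoxazol-6(4H)-one (lactol, both C4 anomers)
Conditions: 2 M aq HCl–1,4-dioxane, 60 °C
Reagents that add atoms: water, O
Why: Acid-catalysed hydrolysis of the mixed acyloxy alkoxy acetal releases l-menthol for recovery and leaves the pseudo-acid, the aryl benzyl ethers and the isoxazoline being stable to dilute acid and C3a being safeguarded because only the cis aldehyde acid can close to the lactol.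

Step 10
Reactants: 13 lactol
Product: 16 (3aS,6aS)-3-(4-benzyloxy-3-methoxyphenyl)-6a-(4-benzyloxy-3-methoxybenzyl)-3a,6a-dihydrofuro[3,4-d]isoxazol-6(4H)-one, via aldehyde acid 14 (not isolated), via hydroxy acid 15 (not isolated)
Conditions: NaBH4 (excess), THF–EtOH, −40 to 0 °C, 13 added to the hydride; then 1 M HCl to pH 2, rt
Reagents that add atoms: none
Why: Borohydride reduction of a pseudo-acid: loss of the acidic proton opens 13 to the carboxylate of 14, which by inverse addition at low temperature always meets excess hydride and is reduced before its C–H between CHO and C=N can enolise, NaBH4 leaving the C=N bond and the carboxylate alone, and acidification closes 15 to the γ-lactone with the original carbonyl carbon retained and both stereocentres unchanged (3aR becomes 3aS only because C4 loses rank).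

Step 11
Reactants: 16 isoxazoline-fused lactone
Product: 18 (3S,4S)-4-(4-benzyloxy-3-methoxybenzoyl)-3-(4-benzyloxy-3-methoxybenzyl)-3-hydroxydihydrofuran-2(3H)-one, via hydroxy imine 17 (not isolated)
Conditions: H2 (1 atm), Raney Ni, B(OH)3, MeOH–THF–H2O, rt
Reagents that add atoms: water, O
Why: Reductive N–O cleavage of a 2-isoxazoline over Raney Ni in the presence of boric acid, which hydrolyses imine 17 as it forms and buffers the ammonia, unmasks the aldol-type β-hydroxy ketone near neutrality, so retro-aldol cleavage, dehydration and epimerisation at C4 should be avoided and no stereocentre is touched.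

Step 12
Reactants: 18 dibenzyl β-hydroxy ketone
Product: 19 (3S,4S)-3-hydroxy-4-(4-hydroxy-3-methoxybenzoyl)-3-(4-hydroxy-3-methoxybenzyl)dihydrofuran-2(3H)-one
Conditions: H2 (1 atm), Pd/C, EtOAc, rt, stopped after two equivalents of H2
Reagents that add atoms: none
Why: Hydrogenolysis of aryl benzyl ethers over Pd/C in a neutral solvent is much faster than reduction of the electron-rich aryl ketone, so interrupting the reaction after two equivalents of H2 should give the bisphenol without touching C7'.

Step 13
Reactants: 19 free-phenol β-hydroxy ketone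
Product: 21 (3S,4R)-3-hydroxy-4-[(R)-hydroxy(4-hydroxy-3-methoxyphenyl)methyl]-3-(4-hydroxy-3-methoxybenzyl)dihydrofuran-2(3H)-one (CNP0352022.1), via alkoxyborohydride 20 (not isolated)
Conditions: Me4NBH(OAc)3 (excess), MeCN–AcOH 1:1, −30 to −20 °C; aqueous work-up at pH 5–6
Reagents that add atoms: none
Why: Evans–Saksena hydroxyl-directed reduction: the C3 hydroxyl displaces acetate on boron (20) and hydride travels within a chair-like six-membered array (H, B, O, C3, C4, C7') in which the C3 benzyl group and the ketone aryl group sit equatorial while the tied-back lactone C2 takes the axial site (the other chair would press the benzyl group against the boron acetate), so the Si face of the acid-activated carbonyl is attacked and C7' becomes (R), C4 changing from S to R only because C7' loses rank, and the acid- and hydrogenolysis-sensitive p-hydroxybenzylic alcohol appears only in the last flask.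

Compound list
1 | (5R)-5-[(1R,2S,5R)-menthyloxy]furan-2(5H)-one | O=C1C=C[C@H](O[C@@H]2C[C@H](C)CC[C@H]2C(C)C)O1 | starting material
2 | (5R)-3,4-dibromo-5-(l-menthyloxy)dihydrofuran-2(3H)-one, trans-dibromide, C3/C4 not controlled and erased in the elimination | O=C1C(Br)C(Br)[C@H](O[C@@H]2C[C@H](C)CC[C@H]2C(C)C)O1 | intermediate
3 | (5R)-3-bromo-5-(l-menthyloxy)furan-2(5H)-one | O=C1C(Br)=C[C@H](O[C@@H]2C[C@H](C)CC[C@H]2C(C)C)O1 | intermediate
4 | 4-benzyloxy-3-methoxybenzaldehyde | COc1cc(C=O)ccc1OCc1ccccc1 | starting material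
5 | (4-benzyloxy-3-methoxyphenyl)methanol | COc1cc(CO)ccc1OCc1ccccc1 | intermediate
6 | 4-benzyloxy-3-methoxybenzyl chloride | COc1cc(CCl)ccc1OCc1ccccc1 | intermediate
7 | (4-benzyloxy-3-methoxybenzyl)zinc chloride | COc1cc(C[Zn]Cl)ccc1OCc1ccccc1 | intermediate
8 | (5R)-3-(4-benzyloxy-3-methoxybenzyl)-5-(l-menthyloxy)furan-2(5H)-one | O=C1C(Cc2ccc(OCc3ccccc3)c(OC)c2)=C[C@H](O[C@@H]2C[C@H](C)CC[C@H]2C(C)C)O1 | intermediate
9 | (E)-4-benzyloxy-3-methoxybenzaldehyde oxime | COc1cc(/C=N/O)ccc1OCc1ccccc1 | intermediate
10 | (Z)-4-benzyloxy-N-hydroxy-3-methoxybenzimidoyl chloride | Cl/C(=N\O)c1ccc(OCc2ccccc2)c(OC)c1 | intermediate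
11 | 4-benzyloxy-3-methoxybenzonitrile oxide | [O-][N+]#Cc1ccc(OCc2ccccc2)c(OC)c1 | intermediate
12 | (3aR,4R,6aS)-3-(4-benzyloxy-3-methoxyphenyl)-6a-(4-benzyloxy-3-methoxybenzyl)-4-(l-menthyloxy)-3a,6a-dihydrofuro[3,4-d]isoxazol-6(4H)-one | O=C1O[C@@H](O[C@@H]3C[C@H](C)CC[C@H]3C(C)C)[C@@H]2C(c3ccc(OCc4ccccc4)c(OC)c3)=NO[C@]12Cc1ccc(OCc2ccccc2)c(OC)c1 | intermediate
13 | (3aR,6aS)-4-hydroxy analogue of 12 (lactol, C4 anomers) | O=C1OC(O)[C@@H]2C(c3ccc(OCc4ccccc4)c(OC)c3)=NO[C@]12Cc1ccc(OCc2ccccc2)c(OC)c1 | intermediate
14 | (4R,5S)-3-(4-benzyloxy-3-methoxyphenyl)-5-(4-benzyloxy-3-methoxybenzyl)-4-formyl-4,5-dihydroisoxazole-5-carboxylic acid | O=C[C@@H]1C(c2ccc(OCc3ccccc3)c(OC)c2)=NO[C@]1(Cc1ccc(OCc2ccccc2)c(OC)c1)C(=O)O | intermediate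
15 | (4S,5S)-3-(4-benzyloxy-3-methoxyphenyl)-5-(4-benzyloxy-3-methoxybenzyl)-4-(hydroxymethyl)-4,5-dihydroisoxazole-5-carboxylic acid | OC[C@@H]1C(c2ccc(OCc3ccccc3)c(OC)c2)=NO[C@]1(Cc1ccc(OCc2ccccc2)c(OC)c1)C(=O)O | intermediate
16 | (3aS,6aS)-3-(4-benzyloxy-3-methoxyphenyl)-6a-(4-benzyloxy-3-methoxybenzyl)-3a,6a-dihydrofuro[3,4-d]isoxazol-6(4H)-one | O=C1OC[C@@H]2C(c3ccc(OCc4ccccc4)c(OC)c3)=NO[C@]12Cc1ccc(OCc2ccccc2)c(OC)c1 | intermediate
17 | (3S,4S)-3-(4-benzyloxy-3-methoxybenzyl)-4-[(4-benzyloxy-3-methoxyphenyl)(imino)methyl]-3-hydroxydihydrofuran-2(3H)-one | COc1cc(C[C@@]2(O)C(=O)OC[C@@H]2C(=N)c2ccc(OCc3ccccc3)c(OC)c2)ccc1OCc1ccccc1 | intermediate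
18 | (3S,4S)-4-(4-benzyloxy-3-methoxybenzoyl)-3-(4-benzyloxy-3-methoxybenzyl)-3-hydroxydihydrofuran-2(3H)-one | COc1cc(C[C@@]2(O)C(=O)OC[C@@H]2C(=O)c2ccc(OCc3ccccc3)c(OC)c2)ccc1OCc1ccccc1 | intermediate
19 | (3S,4S)-3-hydroxy-4-(4-hydroxy-3-methoxybenzoyl)-3-(4-hydroxy-3-methoxybenzyl)dihydrofuran-2(3H)-one | COc1cc(C[C@@]2(O)C(=O)OC[C@@H]2C(=O)c2ccc(O)c(OC)c2)ccc1O | intermediate
20 | tetramethylammonium diacetoxy(hydrido)borate bound through the C3 oxygen of 19 | C[N+](C)(C)C.COc1cc(C[C@@]2(O[BH-](OC(C)=O)OC(C)=O)C(=O)OC[C@@H]2C(=O)c2ccc(O)c(OC)c2)ccc1O | intermediate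
21 | (3S,4R)-3-hydroxy-4-[(R)-hydroxy(4-hydroxy-3-methoxyphenyl)methyl]-3-(4-hydroxy-3-methoxybenzyl)dihydrofuran-2(3H)-one | COc1cc(C[C@@]2(O)C(=O)OC[C@@H]2[C@@H](O)c2ccc(O)c(OC)c2)ccc1O | target

Total step count: 13.
Longest linear sequence: 10 steps (4, 5, 6, 7, 8, 12, 13, 16, 18, 19, 21; steps 2, 3, 4, 5, 8, 9, 10, 11, 12, 13).

Steps most likely to fail

**Step 8.**
- What may go wrong: the trisubstituted alkene, flanked by the benzyl group and the acetal, may react so slowly that dimerisation of the dipole takes over. The electronic bias of the enoate may also override the steric bias and erode regioselectivity.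
- Fallback: a stepwise polar construction of the same centres from 1, 4 and 6, returning to the route at 18.
- Aldehyde 4 is condensed with propane-1,3-dithiol (BF3·OEt2, CH2Cl2) to 2-(4-benzyloxy-3-methoxyphenyl)-1,3-dithiane F1.
- After deprotonation with n-BuLi (THF, −78 °C), F1 adds 1,4 to butenolide 1 anti to the menthyloxy group. The enolate is oxidised in the same flask with 2-(phenylsulfonyl)-3-phenyloxaziridine (Davis oxidation) to (3R,4R,5R)-4-[2-(4-benzyloxy-3-methoxyphenyl)-1,3-dithian-2-yl]-3-hydroxy-5-(l-menthyloxy)dihydrofuran-2(3H)-one F2, whose C3 configuration is of no consequence.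
- Double deprotonation with LiN(i-Pr)2 (THF–DMPU) and alkylation with chloride 6 (Bu4NI) brings the benzyl group in anti to the bulky dithianyl group and so leaves the tertiary OH cis to it. This gives (3S,4R,5R)-3-(4-benzyloxy-3-methoxybenzyl)-4-[2-(4-benzyloxy-3-methoxyphenyl)-1,3-dithian-2-yl]-3-hydroxy-5-(l-menthyloxy)dihydrofuran-2(3H)-one F3.
- NaBH4 and KOH in EtOH followed by HCl take the acetal carbon to CH2, giving (3S,4S)-3-(4-benzyloxy-3-methoxybenzyl)-4-[2-(4-benzyloxy-3-methoxyphenyl)-1,3-dithian-2-yl]-3-hydroxydihydrofuran-2(3H)-one F4.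
- MeI with CaCO3 in aqueous MeCN then unmasks the ketone, which is 18.

**Step 10.**
- What may go wrong: enolisation of the open aldehyde before hydride arrives would cause loss of configuration at the ring CH or β-elimination of the isoxazoline oxygen.
- Fallback: from lactol 13 the anionic ring opening is replaced by ionic hydrogenation (Et3SiH, BF3·OEt2, CH2Cl2, −40 to 0 °C).
- Silane hydride captures the Lewis-acid-activated C4, either as the oxocarbenium ion or as the complexed aldehyde that relactonises. No base is ever present, and the sequence returns directly at 16.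

**Step 13.**
- What may go wrong: the hindered, electron-poor tertiary hydroxyl may fail to exchange onto boron. Reduction of the deactivated p-hydroxyaryl ketone would then stall, or it would run intermolecularly with poor facial selectivity.
- Fallback: from 19 stereocontrol is moved from the substrate to a catalyst by Corey–Bakshi–Shibata reduction with (S)-2-methyl-CBS-oxazaborolidine and excess BH3·SMe2 (THF, −20 °C). The three OH groups consume borane first.
- The catalyst treats the aryl group as the large substituent and presents hydride to the Si face. A methanol quench returns the route at 21.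

Further compounds
F1 | step 8 | 2-(4-benzyloxy-3-methoxyphenyl)-1,3-dithiane | COc1cc(C2SCCCS2)ccc1OCc1ccccc1
F2 | step 8 | (3R,4R,5R)-4-[2-(4-benzyloxy-3-methoxyphenyl)-1,3-dithian-2-yl]-3-hydroxy-5-(l-menthyloxy)dihydrofuran-2(3H)-one | O=C1O[C@@H](O[C@@H]2C[C@H](C)CC[C@H]2C(C)C)[C@H](C2(c3ccc(OCc4ccccc4)c(OC)c3)SCCCS2)[C@H]1O
F3 | step 8 | (3S,4R,5R)-3-(4-benzyloxy-3-methoxybenzyl)-4-[2-(4-benzyloxy-3-methoxyphenyl)-1,3-dithian-2-yl]-3-hydroxy-5-(l-menthyloxy)dihydrofuran-2(3H)-one | O=C1O[C@@H](O[C@@H]2C[C@H](C)CC[C@H]2C(C)C)[C@H](C2(c3ccc(OCc4ccccc4)c(OC)c3)SCCCS2)[C@@]1(O)Cc1ccc(OCc2ccccc2)c(OC)c1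
F4 | step 8 | (3S,4S)-3-(4-benzyloxy-3-methoxybenzyl)-4-[2-(4-benzyloxy-3-methoxyphenyl)-1,3-dithian-2-yl]-3-hydroxydihydrofuran-2(3H)-one | O=C1OC[C@H](C2(c3ccc(OCc4ccccc4)c(OC)c3)SCCCS2)[C@@]1(O)Cc1ccc(OCc2ccccc2)c(OC)c1
F0 | step 10 | none | none
F0 | step 13 | none | none
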